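The leftover was what I wanted first: how much starting material Sunday's flask still held at its last reading, since Saturday's flask has the same charge and is asked about much later.

| flask | starting material | partner | free catalyst | time |
|---|---|---|---|---|
| Sunday's | 0.200 M | 0.240 M | 0.0160 M |  |
| Friday's | 0.0800 M | 0.120 M | 0.0160 M |  |
| Tuesday's | 0.600 M | 0.240 M | 0.0160 M |  |
| Thursday's | 0.200 M | 0.240 M | 0.0320 M |  |
| Saturday's | 0.200 M | 0.240 M | 0.0160 M | 27 min |

- Sunday's run (time / min: [target] / M): 1.1: 0.0200; 2.2: 0.0402; 3.4: 0.0595; 4.5: 0.0725; 5.6: 0.0802; 6.7: 0.0855
- Friday's run (time / min: [target] / M): 1.1: 0.0078; 2.2: 0.0150; 3.4: 0.0212; 4.5: 0.0274; 5.6: 0.0301; 6.7: 0.0312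
- Tuesday's run (time / min: [target] / M): 1.1: 0.0315; 2.2: 0.0784; 3.4: 0.1221; 4.5: 0.1422; 5.6: 0.1459; 6.7: 0.1402
- Thursday's run (time / min: [target] / M): 1.1: 0.0369; 2.2: 0.0680; 3.4: 0.0917; 4.5: 0.1014; 5.6: 0.1059; 6.7: 0.1048

(scatter of a reading: 6 × 10⁻⁴ M)

1. the exponent of [free catalyst] in the starting rate at the charge of the Sunday's run (at the point where two percent of the starting material have become target)
2. the exponent of [starting material] in the starting rate at the charge of the Sunday's run (at the point where two percent of the starting material have become target) (one fixed amount of target, the same in the runs compared)
3. target in the Saturday's run at 27 min, as a share of the starting material charged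

- Overall: starting material + partner -> target, with free catalyst as catalyst.
- Constant volume, constant temperature.
- An order is taken over about fifteen percent of the charge, up and down.

In Sunday's flask starting material is the limiting reagent, 0.200 M against 0.240 M of partner. I booked each mole charged under one of three entries: leftover, target, or target since lost, and whatever the catalyst held at a given moment was counted with the leftover. Target is read, but the loss needs a constant. I assumed that target is lost in proportion to its own concentration.

Tuesday's flask gives that constant. Its partner is the smaller charge, and its readings turn down at the end. I booked its whole partner charge as turned by 6.7 min, which may overstate the loss, so the constant is a ceiling: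

area under Tuesday's target curve = 39.6 M·s

k = (partner charged − target read) / area = 0.151 min⁻¹

I call k the loss constant, the share of target lost each minute. Sunday's books at 6.7 min then read:

target = 0.0855 M

lost = k × area = 0.0532 M

leftover = 0.0613 M

Making, the last rise plus the loss, stood near 0.0174 M min⁻¹, so I expected the leftover to clear in 3.53 min. From there the loss has control. Counting the leftover as entering halfway through that time:

target at 27 min = (charge − lost) × exp(−k × time) = 0.00887 M, or 4.44% of the charge

That share leans low, since k is a ceiling.

The forecast gave 0.9 as the order in free catalyst, 0.4 as the order in starting material, and 35% against my 4.44% for Saturday's share, on the ground that “target is being lost”.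

The flask gave 0.84, 0.29 and 11.1%.

    free catalyst + starting material → loaded catalyst + by-product (44.52 M⁻¹ min⁻¹)
    loaded catalyst + partner → target + free catalyst (5.922 M⁻¹ min⁻¹)
    target → decomposed product (0.1176 min⁻¹)
    starting material + partner + target → 2 target (6.480 M⁻² min⁻¹)

Saturday's low share comes from the passing of target into decomposed product: the simulated run of that flask without this step ends at 99.7% instead of 11.1%. My k of 0.151 min⁻¹ stood above that step's 0.118 min⁻¹. In Thursday's flask, making equals loss near the highest reading, 0.1059 M, so k gives making there as 0.0160 M min⁻¹, and the step's own constant gives 0.0125 M min⁻¹, which is 0.385 of its early 0.032 M min⁻¹.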